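## Retrosynthetic overview

1. The target comes from a tetrahydrofuran cycloadduct by cleaving two O–Si(iPr)2–O links with fluoride and seven benzyl ethers by hydrogenolysis.
2. Key disconnection: the two C–C bonds joining the oxygen-flanked carbons C2 and C5 (each bearing a 4-oxyphenyl group) to C3 and C4 of the tetrahydrofuran are cut together, retro-[3+2]. This gives an exo,exo 1,3-diaryl carbonyl ylide, stored as a 2,3-diaryloxirane, and a C2-symmetric (E)-1,2-bis(dihydrobenzofuran-4-yl)ethene. The oxirane hangs from the C3 aryl ring of a dihydrobenzofuran on a removable silicon bridge, put on with a preformed aryloxychlorosilane.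
3. Enabling feature: in the tetrahydrofuran ring the aryl groups on C2 and C5 are cis and the dihydrobenzofuranyl groups on C3 and C4 are trans, so C2/C3 are cis and C4/C5 trans. This is exactly, and only, what suprafacial addition of a W-shaped ylide to an E-olefin gives. The two dihydrobenzofurans are homochiral, so the olefin is one building block used twice.
4. The olefin comes from a two-fold Suzuki coupling of a 4-bromo-2,3-trans-dihydrobenzofuran with (E)-1,2-diborylethene. The bromide comes from an enantioselective rhodium-carbene C–H insertion (cis ring) followed by acid epimerisation at C2.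
5. Ring order: the two dihydrobenzofuran rings first (steps 9 and 10), then the tetrahydrofuran, together with a temporary 15-membered bridge ring, in the key step; fluoride opens the bridge ring again.

Key step: step 16

Assumption: Rh2(S-PTAD)4 is taken to deliver the (3S) series in step 9; if the opposite sense is found, the enantiomeric catalyst Rh2(R-PTAD)4 is used and nothing else changes.

## Route

Step 1
Reactants: 1 1,3-bis(benzyloxy)-5-bromobenzene
Product: 3 2,4-bis(benzyloxy)-6-bromobenzaldehyde, via aryl iminium salt 2 (not isolated)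
Conditions: POCl3, DMF, 0 to 70 °C; then H2O, 0 °C
Reagents that add atoms: N,N-dimethylformamide CN(C)C=O; water O
Why: Vilsmeier–Haack formylation should go para to one benzyloxy group and ortho to the other, at the position next to bromine and not at the more hindered one between the two ethers.

Step 2
Reactants: 3 2,4-bis(benzyloxy)-6-bromobenzaldehyde
Product: 4 4-(benzyloxy)-2-bromo-6-hydroxybenzaldehyde
Conditions: MgBr2·OEt2, toluene/Et2O, 80 °C; then 1 M HCl
Reagents that add atoms: none
Why: chelation of magnesium between the aldehyde oxygen and the ortho ether oxygen activates only that benzyl group for cleavage by bromide (chelation-controlled ortho-debenzylation).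

Step 3
Reactants: 4 4-(benzyloxy)-2-bromo-6-hydroxybenzaldehyde; 5 4-(benzyloxy)benzyl chloride
Product: 6 4-(benzyloxy)-2-{[4-(benzyloxy)phenyl]methoxy}-6-bromobenzaldehyde
Conditions: K2CO3, KI (cat.), DMF, 50 °C
Reagents that add atoms: none
Why: Williamson etherification of the phenol installs the benzylic CH2 that later becomes C2 of the dihydrobenzofuran.

Step 4
Reactants: 7 5-bromobenzene-1,3-diol
Product: 8 3-(benzyloxy)-5-bromophenol
Conditions: BnBr (0.9 equiv), K2CO3, acetone, reflux
Reagents that add atoms: benzyl bromide BrCc1ccccc1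
Why: statistical mono-Williamson alkylation of a symmetric diol, in which the over-alkylated ether is compound 1 and can be fed into step 1.

Step 5
Reactants: 8 3-(benzyloxy)-5-bromophenol
Product: 9 1-(benzyloxy)-3-bromo-5-[(4-methoxyphenyl)methoxy]benzene
Conditions: 4-methoxybenzyl chloride, K2CO3, DMF, 50 °C
Reagents that add atoms: 4-methoxybenzyl chloride COc1ccc(CCl)cc1
Why: Williamson etherification puts an acid-labile ether on the one oxygen that will later carry the silicon bridge.

Step 6
Reactants: 9 1-(benzyloxy)-3-bromo-5-[(4-methoxyphenyl)methoxy]benzene; 6 4-(benzyloxy)-2-{[4-(benzyloxy)phenyl]methoxy}-6-bromobenzaldehyde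
Product: 11 racemic diarylmethanol, via aryl Grignard reagent 10 (not isolated)
Conditions: Mg, 1,2-dibromoethane (cat.), THF, 50 °C; then 6, 0 °C; aq NH4Cl
Reagents that add atoms: none
Why: Grignard addition to the aldehyde joins the two aryl rings, and the carbinol centre, formed as a racemate, is removed in step 7.

Step 7
Reactants: 11 racemic diarylmethanol
Product: 12 diaryl ketone
Conditions: Dess–Martin periodinane, CH2Cl2, rt
Reagents that add atoms: none
Why: Dess–Martin oxidation of a doubly benzylic secondary alcohol.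

Step 8
Reactants: 12 diaryl ketone
Product: 13 diaryl ketone hydrazone
Conditions: N2H4·H2O, AcOH (cat.), n-BuOH, 110 °C
Reagents that add atoms: hydrazine NN
Why: acid-catalysed condensation of hydrazine with the ketone, run hot because the carbonyl has two ortho substituents.

Step 9
Reactants: 13 diaryl ketone hydrazone
Product: 15 cis-(2R,3S)-4-bromo-2,3-diaryl-2,3-dihydrobenzofuran, via diaryldiazomethane 14 (not isolated)
Conditions: MnO2, CH2Cl2, 0 °C; filter; Rh2(S-PTAD)4 (1 mol %; PTAD = (1-adamantyl)(phthalimido)acetate), CH2Cl2, −20 °C to rt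
Reagents that add atoms: none
Why: enantioselective intramolecular 1,5 C–H insertion of a donor/donor rhodium carbene into the ether-activated benzylic C–H, in which the chiral dirhodium carboxylate selects the carbene face (C3 as S) and the concerted insertion places the two aryl groups cis (C2 as R).

Step 10
Reactants: 15 cis-(2R,3S)-4-bromo-2,3-diaryl-2,3-dihydrobenzofuran
Product: 16 3-(benzyloxy)-5-{(2S,3S)-6-(benzyloxy)-2-[4-(benzyloxy)phenyl]-4-bromo-2,3-dihydro-1-benzofuran-3-yl}phenol
Conditions: TFA (5 vol %), anisole (20 equiv), CH2Cl2, 0 °C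
Reagents that add atoms: none
Why: reversible acid ionisation of the O1–C2 bond to the para-benzyloxybenzyl cation and reclosure should give the thermodynamically preferred 2,3-trans ring with C3 untouched (C2 becomes S), while the same acid cleaves the 4-methoxybenzyl ether, whose cation is trapped by anisole.

Step 11
Reactants: 16 trans-bromide phenol (2 equiv); 17 (E)-1,2-bis(4,4,5,5-tetramethyl-1,3,2-dioxaborolan-2-yl)ethene
Product: 18 (E)-1,2-bis{(2S,3S)-6-(benzyloxy)-2-[4-(benzyloxy)phenyl]-3-[3-(benzyloxy)-5-hydroxyphenyl]-2,3-dihydro-1-benzofuran-4-yl}ethene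
Conditions: Pd(OAc)2, SPhos, K3PO4, 1,4-dioxane/H2O, 80 °C
Reagents that add atoms: none
Why: two-fold Suzuki–Miyaura coupling with retention of the E geometry of the diboronate should give the C2-symmetric stilbene, and free phenols are tolerated.

Step 12
Reactants: 19 4-hydroxybenzaldehyde
Product: 20 4-{[chlorodi(propan-2-yl)silyl]oxy}benzaldehyde
Conditions: iPr2SiCl2 (5 equiv), Et3N (1.1 equiv), THF, 0 °C to rt; filter under argon; volatiles and excess silane removed in vacuo; used crude
Reagents that add atoms: dichlorodi(propan-2-yl)silane CC(C)[Si](Cl)(Cl)C(C)C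
Why: monosilylation of a phenol by a dialkyldichlorosilane in large excess (first half of an unsymmetrical silaketal synthesis) should stop at the aryloxychlorosilane, because the excess reagent outcompetes the slower second substitution at the hindered diisopropylsilyl centre.

Step 13
Reactants: 18 C2-symmetric stilbene diol; 20 4-{[chlorodi(propan-2-yl)silyl]oxy}benzaldehyde (2.2 equiv)
Product: 21 bis[(4-formylphenoxy)diisopropylsilyl] ether of 18
Conditions: imidazole, DMAP (cat.), CH2Cl2, 0 °C to rt
Reagents that add atoms: none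
Why: O-silylation of both phenols of 18 by the monofunctional chlorosilane 20 (second half of the silaketal synthesis) should give the two mixed bis(aryloxy)silane tethers, and because each silicon carries only one chloride the two phenols of 18 cannot be bridged or oligomerised.

Step 14
Reactants: 5 4-(benzyloxy)benzyl chloride
Product: 22 1-{[4-(benzyloxy)phenyl]methyl}thiolan-1-ium tetrafluoroborate
Conditions: tetrahydrothiophene, NaBF4, acetone, rt
Reagents that add atoms: tetrahydrothiophene C1CCSC1; sodium tetrafluoroborate [Na+].F[B-](F)(F)F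
Why: S-alkylation of the sulfide by the reactive para-alkoxybenzyl chloride, driven by precipitation of NaCl.

Step 15
Reactants: 22 sulfonium tetrafluoroborate (2.6 equiv); 21 bis-aldehyde
Product: 24 bis-oxirane, via sulfonium benzylide 23 (not isolated)
Conditions: KN(SiMe3)2 (2.4 equiv), THF, −78 °C; then 21, −78 to −20 °C
Reagents that add atoms: none
Why: Corey–Chaykovsky epoxidation of both aryl aldehydes by the semistabilised benzylide should give the trans-2,3-diaryloxiranes, whose configuration is irrelevant because it is erased in step 16; the base is kept below the amount of sulfonium salt so that none is left to attack the aldehydes or the silyl ethers.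

Step 16
Reactants: 24 bis-oxirane
Product: 26 silylene-bridged tetrahydrofuran cycloadduct, via carbonyl ylide 25 (not isolated)
Conditions: 9,10-dicyanoanthracene (10 mol %), 420 nm LEDs, degassed MeCN/CH2Cl2 (1:1), 0.5 mM, 20 °C
Reagents that add atoms: none
Why: Proposed new method: singlet-excited 9,10-dicyanoanthracene oxidises one electron-rich oxirane of 24, the radical cation opens at its C–C bond and back electron transfer releases the exo,exo (W-shaped) 1,3-diaryl carbonyl ylide 25, which adds suprafacially to the tethered E-olefin in a concerted [4π+2π] dipolar cycloaddition; the closest known reaction type is the electron-transfer-sensitised opening of 2,3-diaryloxiranes and capture of the ylides by electron-poor alkenes between molecules, whereas capture by a non-activated stilbene through a silicon tether has not been shown. The tetrahydrofuran closes by this [3+2] cycloaddition (its C2–C3 and C4–C5 bonds form together), and the 15-membered ring that holds the O–Si–O bridge closes with it as a consequence. The W shape of the ylide fixes the two new oxygen-bearing carbons as 2,5-cis, retention of the E olefin fixes C3 and C4 as trans, and these two facts leave only the 2,3-cis/4,5-trans arrangement of the target, with no endo/exo issue because both ylide termini carry 4-oxyphenyl groups that end as the same 4-hydroxyphenyl group and the olefin is C2-symmetric. The step needs π-facial selectivity relative to the dihydrobenzofurans, and the bridge secures it: the O–Si–O link spans only about 2.6 Å from the C3 aryl ring, so the ylide can reach the olefin only from the face on which the two C3 aryl rings lie in the s-trans styrene rotamers (olefinic C–H syn to C3), which should give the (2S,3S,4S,5R) ring on a face that a free ylide would be expected to avoid. It also needs the E geometry to survive and the ylide to be trapped before it is lost: the triplet of the sensitiser lies below that of stilbene and stilbene radical cations relax to the E form, while reclosure of unreacted ylide to the oxirane simply returns the precursor, as does ylide formation on the second, spectator arm, which is equivalent by symmetry.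

Step 17
Reactants: 26 silylene-bridged tetrahydrofuran cycloadduct
Product: 27 heptabenzyl ether triphenol
Conditions: Bu4NF, AcOH, THF, 0 °C
Reagents that add atoms: none
Why: fluoride attacks silicon and releases the aryl oxides of both the bridge and the spectator arm, while acetic acid protonates the phenoxides so that the para-hydroxybenzylic ring C–O bonds are not opened.

Step 18
Reactants: 27 heptabenzyl ether triphenol
Product: 28 target CNP0270490.1
Conditions: H2 (1 atm), Pd/C (10 % palladium on carbon), EtOAc/MeOH, rt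
Reagents that add atoms: none
Why: neutral catalytic hydrogenolysis should remove the seven primary benzyl aryl ethers faster than it touches the secondary benzylic C–O bonds inside the rings, and no stereocentre is exposed to acid or base.

## Compound list

1 | 1,3-bis(benzyloxy)-5-bromobenzene | Brc1cc(OCc2ccccc2)cc(OCc2ccccc2)c1 | starting material
2 | {[2,4-bis(benzyloxy)-6-bromophenyl]methylidene}dimethylammonium dichlorophosphate | C[N+](C)=Cc1c(Br)cc(OCc2ccccc2)cc1OCc1ccccc1.[O-]P(=O)(Cl)Cl | intermediate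
3 | 2,4-bis(benzyloxy)-6-bromobenzaldehyde | O=Cc1c(Br)cc(OCc2ccccc2)cc1OCc1ccccc1 | intermediate
4 | 4-(benzyloxy)-2-bromo-6-hydroxybenzaldehyde | O=Cc1c(Br)cc(OCc2ccccc2)cc1O | intermediate
5 | 4-(benzyloxy)benzyl chloride | ClCc1ccc(OCc2ccccc2)cc1 | starting material
6 | 4-(benzyloxy)-2-{[4-(benzyloxy)phenyl]methoxy}-6-bromobenzaldehyde | O=Cc1c(Br)cc(OCc2ccccc2)cc1OCc1ccc(OCc2ccccc2)cc1 | intermediate
7 | 5-bromobenzene-1,3-diol | Oc1cc(O)cc(Br)c1 | starting material
8 | 3-(benzyloxy)-5-bromophenol | Oc1cc(Br)cc(OCc2ccccc2)c1 | intermediate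
9 | 1-(benzyloxy)-3-bromo-5-[(4-methoxyphenyl)methoxy]benzene | COc1ccc(COc2cc(Br)cc(OCc3ccccc3)c2)cc1 | intermediate
10 | {3-(benzyloxy)-5-[(4-methoxyphenyl)methoxy]phenyl}magnesium bromide | COc1ccc(COc2cc([Mg]Br)cc(OCc3ccccc3)c2)cc1 | intermediate
11 | {3-(benzyloxy)-5-[(4-methoxyphenyl)methoxy]phenyl}[4-(benzyloxy)-2-{[4-(benzyloxy)phenyl]methoxy}-6-bromophenyl]methanol (racemic) | OC(c1cc(OCc2ccccc2)cc(OCc2ccc(OC)cc2)c1)c1c(Br)cc(OCc2ccccc2)cc1OCc1ccc(OCc2ccccc2)cc1 | intermediate
12 | {3-(benzyloxy)-5-[(4-methoxyphenyl)methoxy]phenyl}[4-(benzyloxy)-2-{[4-(benzyloxy)phenyl]methoxy}-6-bromophenyl]methanone | O=C(c1cc(OCc2ccccc2)cc(OCc2ccc(OC)cc2)c1)c1c(Br)cc(OCc2ccccc2)cc1OCc1ccc(OCc2ccccc2)cc1 | intermediate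
13 | hydrazone of ketone 12 (C=N geometry not defined) | NN=C(c1cc(OCc2ccccc2)cc(OCc2ccc(OC)cc2)c1)c1c(Br)cc(OCc2ccccc2)cc1OCc1ccc(OCc2ccccc2)cc1 | intermediate
14 | diaryldiazomethane from 13 | [N-]=[N+]=C(c1cc(OCc2ccccc2)cc(OCc2ccc(OC)cc2)c1)c1c(Br)cc(OCc2ccccc2)cc1OCc1ccc(OCc2ccccc2)cc1 | intermediate
15 | (2R,3S)-6-(benzyloxy)-2-[4-(benzyloxy)phenyl]-3-{3-(benzyloxy)-5-[(4-methoxyphenyl)methoxy]phenyl}-4-bromo-2,3-dihydro-1-benzofuran (2,3-cis) | c7ccccc7COc1ccc([C@@H]2Oc3cc(OCc7ccccc7)cc(Br)c3[C@@H]2c2cc(OCc7ccccc7)cc(OCc8ccc(OC)cc8)c2)cc1 | intermediate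
16 | 3-(benzyloxy)-5-{(2S,3S)-6-(benzyloxy)-2-[4-(benzyloxy)phenyl]-4-bromo-2,3-dihydro-1-benzofuran-3-yl}phenol (2,3-trans) | c7ccccc7COc1ccc([C@H]2Oc3cc(OCc7ccccc7)cc(Br)c3[C@@H]2c2cc(OCc7ccccc7)cc(O)c2)cc1 | intermediate
17 | (E)-1,2-bis(4,4,5,5-tetramethyl-1,3,2-dioxaborolan-2-yl)ethene | CC1(C)OB(OC1(C)C)/C=C/B1OC(C)(C)C(C)(C)O1 | starting material
18 | (E)-1,2-bis{(2S,3S)-6-(benzyloxy)-2-[4-(benzyloxy)phenyl]-3-[3-(benzyloxy)-5-hydroxyphenyl]-2,3-dihydro-1-benzofuran-4-yl}ethene | c7ccccc7COc1ccc([C@H]2Oc3cc(OCc7ccccc7)cc(/C=C/c5cc(OCc7ccccc7)cc6c5[C@H](c5cc(OCc7ccccc7)cc(O)c5)[C@@H](c5ccc(OCc7ccccc7)cc5)O6)c3[C@@H]2c2cc(OCc7ccccc7)cc(O)c2)cc1 | intermediate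
19 | 4-hydroxybenzaldehyde | O=Cc1ccc(O)cc1 | starting material
20 | 4-{[chlorodi(propan-2-yl)silyl]oxy}benzaldehyde | O=Cc1ccc(O[Si](Cl)(C(C)C)C(C)C)cc1 | intermediate
21 | bis-aldehyde: each phenolic oxygen of 18 joined through Si(iPr)2 to the oxygen of a 4-formylphenoxy group | c7ccccc7COc1ccc([C@H]2Oc3cc(OCc7ccccc7)cc(/C=C/c5cc(OCc7ccccc7)cc6c5[C@H](c5cc(OCc7ccccc7)cc(O[Si](C(C)C)(C(C)C)Oc8ccc(C=O)cc8)c5)[C@@H](c5ccc(OCc7ccccc7)cc5)O6)c3[C@@H]2c2cc(OCc7ccccc7)cc(O[Si](C(C)C)(C(C)C)Oc8ccc(C=O)cc8)c2)cc1 | intermediate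
22 | 1-{[4-(benzyloxy)phenyl]methyl}thiolan-1-ium tetrafluoroborate | F[B-](F)(F)F.c1ccccc1COc1ccc(C[S+]2CCCC2)cc1 | intermediate
23 | [4-(benzyloxy)phenyl]methylide of thiolanium (sulfonium benzylide) | c1ccccc1COc1ccc([CH-][S+]2CCCC2)cc1 | intermediate
24 | bis-oxirane: each formyl group of 21 converted into a trans-3-[4-(benzyloxy)phenyl]oxiran-2-yl group; oxirane configuration not controlled, the (R,R) form of each is drawn | c7ccccc7COc1ccc([C@H]2Oc3cc(OCc7ccccc7)cc(/C=C/c5cc(OCc7ccccc7)cc6c5[C@H](c5cc(OCc7ccccc7)cc(O[Si](C(C)C)(C(C)C)Oc8ccc(cc8)[C@@H]9[C@H](O9)c8ccc(OCc7ccccc7)cc8)c5)[C@@H](c5ccc(OCc7ccccc7)cc5)O6)c3[C@@H]2c2cc(OCc7ccccc7)cc(O[Si](C(C)C)(C(C)C)Oc8ccc(cc8)[C@@H]9[C@H](O9)c8ccc(OCc7ccccc7)cc8)c2)cc1 | intermediate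
25 | carbonyl ylide: one oxirane of 24 opened at its C–C bond to the exo,exo (W-shaped) ylide ArCH(−)–O(+)=CHAr′, the other arm unchanged | c7ccccc7COc1ccc([C@H]2Oc3cc(OCc7ccccc7)cc(/C=C/c5cc(OCc7ccccc7)cc6c5[C@H](c5cc(OCc7ccccc7)cc(O[Si](C(C)C)(C(C)C)Oc8ccc(cc8)[CH-]/[O+]=C/c8ccc(OCc7ccccc7)cc8)c5)[C@@H](c5ccc(OCc7ccccc7)cc5)O6)c3[C@@H]2c2cc(OCc7ccccc7)cc(O[Si](C(C)C)(C(C)C)Oc8ccc(cc8)[C@@H]9[C@H](O9)c8ccc(OCc7ccccc7)cc8)c2)cc1 | intermediate
26 | cycloadduct: (2S,3S,4S,5R)-tetrahydrofuran bearing 2-[4-(benzyloxy)phenyl], 3- and 4-[(2S,3S)-dihydrobenzofuran-4-yl] and a 5-(4-oxyphenyl) group whose oxygen is bridged through Si(iPr)2 to the C3 aryl ring of the dihydrobenzofuran on C4; the spectator oxirane arm is unchanged | c7ccccc7COc1ccc([C@H]2Oc3cc(OCc7ccccc7)cc([C@@H]4[C@@H](c5cc(OCc7ccccc7)cc6c5[C@H](c5cc(OCc7ccccc7)cc(O[Si]8(C(C)C)C(C)C)c5)[C@@H](c5ccc(OCc7ccccc7)cc5)O6)[C@H](c5ccc(O8)cc5)O[C@@H]4c4ccc(OCc7ccccc7)cc4)c3[C@@H]2c2cc(OCc7ccccc7)cc(O[Si](C(C)C)(C(C)C)Oc8ccc(cc8)[C@@H]9[C@H](O9)c8ccc(OCc7ccccc7)cc8)c2)cc1 | intermediate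
27 | heptabenzyl ether of the target with three free phenols (the 4-hydroxyphenyl on C5 of the tetrahydrofuran and one hydroxyl on each C3 aryl ring) | c7ccccc7COc1ccc([C@H]2Oc3cc(OCc7ccccc7)cc([C@@H]4[C@@H](c5cc(OCc7ccccc7)cc6c5[C@H](c5cc(OCc7ccccc7)cc(O)c5)[C@@H](c5ccc(OCc7ccccc7)cc5)O6)[C@H](c5ccc(O)cc5)O[C@@H]4c4ccc(OCc7ccccc7)cc4)c3[C@@H]2c2cc(OCc7ccccc7)cc(O)c2)cc1 | intermediate
28 | CNP0270490.1: (2S,3S,4S,5R)-2,5-bis(4-hydroxyphenyl)-3,4-bis[(2S,3S)-3-(3,5-dihydroxyphenyl)-6-hydroxy-2-(4-hydroxyphenyl)-2,3-dihydro-1-benzofuran-4-yl]tetrahydrofuran | Oc1ccc([C@H]2Oc3cc(O)cc([C@@H]4[C@@H](c5cc(O)cc6c5[C@H](c5cc(O)cc(O)c5)[C@@H](c5ccc(O)cc5)O6)[C@H](c5ccc(O)cc5)O[C@@H]4c4ccc(O)cc4)c3[C@@H]2c2cc(O)cc(O)c2)cc1 | target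

## Step count and risks

Total step count: 18. Longest linear sequence: 14 steps (1, 2, 3, 6, 7, 8, 9, 10, 11, 13, 15, 16, 17, 18).

Steps most likely to fail:

1. Step 16 (proposed new method). The tethered ylide may reclose to the oxirane or fragment faster than it is trapped across the 15-membered ring, and hole transfer to the stilbene may divert material into oxidation of the olefin. The fallback gives up the cycloaddition and builds the ring by the known oxidative route of this natural product family, which joins the two olefinic carbons of like polarity and brings in the ring oxygen as water. It sets out from bromide 16. Heck coupling with 4-acetoxystyrene (Pd(OAc)2, P(o-tol)3, Et3N, DMF, 100 °C) should give the (E)-stilbene acetate F1, and methanolysis (K2CO3, MeOH) the 4-hydroxystilbene F2, a benzyl-protected ε-viniferin. One-electron oxidation (FeCl3·6H2O, acetone/H2O) should couple two phenoxyl radicals of F2 at the olefinic carbons next to the dihydrobenzofurans to give the bis(quinone methide) F3, which is not isolated. Water adds to one quinone methide and the benzylic alcohol so formed adds to the other, closing the tetrahydrofuran diol F4. This sequence is not stereospecific, so F4 has to be separated from its ring diastereomers by preparative HPLC. Hydrogenolysis as in step 18 then brings the route back at target 28.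

2. Step 9. The ortho bromine twists the carbene out of the plane of its aryl ring, which may erode the enantio- and cis-selectivity of the insertion. The fallback replaces catalyst control by resolution. It sets out from hydrazone 13: oxidation as before and insertion with the achiral catalyst Rh2(esp)2 (esp = α,α,α′,α′-tetramethyl-1,3-benzenedipropionate) should give the cis ring as a racemate, that is 15 together with its enantiomer F5. The two are separated by preparative chromatography on a chiral stationary phase, and the route is rejoined at 15.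

3. Step 18. Hydrogenolysis of the doubly benzylic ring C–O bonds (O1–C2 of each dihydrobenzofuran, and the C2–O and C5–O bonds of the tetrahydrofuran) may compete with removal of the seven benzyl ethers. The fallback sets out from 27 and goes straight to 28: BCl3 with pentamethylbenzene as benzyl-cation trap in CH2Cl2 at −78 °C cleaves aryl benzyl ethers by Lewis-acid-assisted ionisation, a mode that cannot reduce the ring C–O bonds. It makes no new compound.

Further compounds

F1 | step 16 | 4-[(E)-2-{(2S,3S)-6-(benzyloxy)-2-[4-(benzyloxy)phenyl]-3-[3-(benzyloxy)-5-hydroxyphenyl]-2,3-dihydro-1-benzofuran-4-yl}ethenyl]phenyl acetate | c7ccccc7COc1ccc([C@H]2Oc3cc(OCc7ccccc7)cc(/C=C/c8ccc(OC(C)=O)cc8)c3[C@@H]2c2cc(OCc7ccccc7)cc(O)c2)cc1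
F2 | step 16 | 3-(benzyloxy)-5-{(2S,3S)-6-(benzyloxy)-2-[4-(benzyloxy)phenyl]-4-[(E)-2-(4-hydroxyphenyl)ethenyl]-2,3-dihydro-1-benzofuran-3-yl}phenol | c7ccccc7COc1ccc([C@H]2Oc3cc(OCc7ccccc7)cc(/C=C/c8ccc(O)cc8)c3[C@@H]2c2cc(OCc7ccccc7)cc(O)c2)cc1
F3 | step 16 | bis(quinone methide): 2,3-bis(dihydrobenzofuran-4-yl)butane-1,4-diylidene core with a 4-oxocyclohexa-2,5-dienylidene on each end, central carbons configured as in the target | c7ccccc7COc1ccc([C@H]2Oc3cc(OCc7ccccc7)cc([C@@H](C=C4C=CC(=O)C=C4)[C@@H](c5cc(OCc7ccccc7)cc6c5[C@H](c5cc(OCc7ccccc7)cc(O)c5)[C@@H](c5ccc(OCc7ccccc7)cc5)O6)C=C4C=CC(=O)C=C4)c3[C@@H]2c2cc(OCc7ccccc7)cc(O)c2)cc1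
F4 | step 16 | hexabenzyl ether of the target with four free phenols (both 4-hydroxyphenyl groups of the tetrahydrofuran and one hydroxyl on each C3 aryl ring) | c7ccccc7COc1ccc([C@H]2Oc3cc(OCc7ccccc7)cc([C@@H]4[C@@H](c5cc(OCc7ccccc7)cc6c5[C@H](c5cc(OCc7ccccc7)cc(O)c5)[C@@H](c5ccc(OCc7ccccc7)cc5)O6)[C@H](c5ccc(O)cc5)O[C@@H]4c4ccc(O)cc4)c3[C@@H]2c2cc(OCc7ccccc7)cc(O)c2)cc1
F5 | step 9 | (2S,3R)-6-(benzyloxy)-2-[4-(benzyloxy)phenyl]-3-{3-(benzyloxy)-5-[(4-methoxyphenyl)methoxy]phenyl}-4-bromo-2,3-dihydro-1-benzofuran (enantiomer of 15) | c7ccccc7COc1ccc([C@H]2Oc3cc(OCc7ccccc7)cc(Br)c3[C@H]2c2cc(OCc7ccccc7)cc(OCc8ccc(OC)cc8)c2)cc1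
F0 | step 18 | none | none
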